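**Plan**

1. Locants used: ring A = C1(=O), C2, C3(O), C4(Me2), C5, C10; ether bridge C3–O–C6H2–C5; lactone ring = C10–C20H2–O–C7(=O)–C8(OH)–C9; ring C = C8, C9, C11–C14; C13 carries C16(=C17H2)–C15HO.
2. Retrosynthesis: the C15 aldehyde and the C1 ketone go back to allylic C–H; the C3–O bond is cut (oxa-Michael); the C7 lactone goes back to a lactol and a C7 dithiane, with C20 as a γ-lactone carbonyl on O–C8; ring A is then cut at C4–C5; then C10–C5 and C10–C1 (two lactone enolate alkylations), C8–C7, C13–C16 and C9–C10.
3. Enabling feature: C5 is α to the oxidised ether carbon C6, and C4 is the far end of an allyl unit C2–C3=C4 whose alkene is what the C1 ketone and the C3 ether later need; ring A is therefore the product of an Ireland–Claisen ring contraction of a spiro δ-lactone (C6 acyl on O–C2, 2-methylpropenyl on C2).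
4. Forward: cyclohexenone → 2,5-trans ketone (ring C) → cis-fused γ-lactone template → quaternary C10 → spiro δ-lactone → ring A (C4–C5) → reduction → six-membered lactol (C7/C20) → two allylic oxidations → ether ring → lactone.
5. Stereochemistry: C13 by Rh/(R)-BINAP addition; C9 by equilibration; C8 by equatorial attack of the dithiane anion; C10 by alkylation of the bicyclic lactone anti to the C9–C11 bond; C2 by CBS reduction; C5 by chirality transfer from C2; C3 by the bridge geometry.

Key step: step 10

Remark: silyl ether 8 is taken as purchasable; the absolute sense of the Rh/(R)-BINAP addition and of the (R)-CBS reduction (alkenyl as the larger ketone substituent) is assigned from the usual models.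

**Step 1**
Reactants: 1 cyclohex-2-en-1-one; 2 methyl bromoacetate
Product: 3 methyl 2-(2-oxocyclohex-3-en-1-yl)acetate (racemic)
Conditions: LiN(iPr)2, THF, −78 °C; then 2, DMPU, −78 to −30 °C
Reagents that add atoms: none
Why: kinetic α′-deprotonation of the enone gives the cross-conjugated enolate, which should be C-alkylated by the α-bromo ester (enolate alkylation); the new centre C9 is racemic here and is corrected in step 2.

**Step 2**
Reactants: 3 methyl 2-(2-oxocyclohex-3-en-1-yl)acetate; 4 4,4,5,5-tetramethyl-2-(prop-1-en-2-yl)-1,3,2-dioxaborolane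
Product: 5 methyl 2-[(1S,4R)-2-oxo-4-(prop-1-en-2-yl)cyclohexyl]acetate
Conditions: [Rh(cod)Cl]2 (cat.), (R)-BINAP, K3PO4, dioxane/H2O, 60 °C; then DBU, CH2Cl2, rt
Reagents that add atoms: none
Why: the Hayashi–Miyaura rhodium/BINAP 1,4-addition should set C13 under catalyst control on both enantiomers of 3, and DBU then equilibrates the enolisable C9 to the diequatorial 2,5-trans ketone, so the step should be stereoconvergent.

**Step 3**
Reactants: 5 methyl 2-[(1S,4R)-2-oxo-4-(prop-1-en-2-yl)cyclohexyl]acetate; 6 1,3-dithiane
Product: 7 (3aS,6R,7aS)-7a-(1,3-dithian-2-yl)-6-(prop-1-en-2-yl)hexahydro-1-benzofuran-2(3H)-one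
Conditions: 6, n-BuLi, THF, −30 °C; then 5, −78 °C to rt; aq. NH4Cl
Reagents that add atoms: none
Why: the bulky 2-lithio-1,3-dithiane (Corey–Seebach acyl anion equivalent) should attack the C8 carbonyl from the equatorial side, and the resulting axial alkoxide, cis to the acetate arm, closes the γ-lactone with loss of methoxide, which sets C8.

**Step 4**
Reactants: 8 trimethyl[(2-methylbut-3-yn-2-yl)oxy]silane
Product: 9 4-methyl-4-[(trimethylsilyl)oxy]pent-2-yn-1-ol
Conditions: n-BuLi, THF, −78 °C; (CH2O)n, −78 °C to rt; aq. NH4Cl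
Reagents that add atoms: formaldehyde (from paraformaldehyde), C=O
Why: hydroxymethylation of a lithium acetylide with formaldehyde is a standard 1,2-addition and creates no stereocentre.

**Step 5**
Reactants: 9 4-methyl-4-[(trimethylsilyl)oxy]pent-2-yn-1-ol
Product: 10 [(5-bromo-2-methylpent-3-yn-2-yl)oxy]trimethylsilane
Conditions: CBr4, PPh3, 2,6-lutidine, CH2Cl2, 0 °C
Reagents that add atoms: carbon tetrabromide, BrC(Br)(Br)Br
Why: the Appel reaction converts the primary propargylic alcohol into the bromide under buffered conditions that should leave the tertiary silyl ether intact.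

**Step 6**
Reactants: 7 (3aS,6R,7aS)-7a-(1,3-dithian-2-yl)-6-(prop-1-en-2-yl)hexahydro-1-benzofuran-2(3H)-one; 10 [(5-bromo-2-methylpent-3-yn-2-yl)oxy]trimethylsilane
Product: 11 lactone 7 carrying at C10 a 4-methyl-4-(trimethylsilyloxy)pent-2-ynyl group cis to H-9
Conditions: LiN(iPr)2, THF, −78 °C; then 10, DMPU, −78 to −40 °C
Reagents that add atoms: none
Why: lactone enolate alkylation with a propargylic bromide (SN2) attaches the C1–C4 arm; the C10 configuration formed here is of no consequence because C10 is planarised again in step 7.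

**Step 7**
Reactants: 11 mono-alkylated lactone; 2 methyl bromoacetate
Product: 12 lactone with quaternary C10 carrying the CH2CO2Me arm (C5–C6) on the face of H-9 and the silyloxypentynyl arm (C1–C4) on the face of C11
Conditions: LiN(iPr)2, THF/DMPU, −78 °C; then 2, −78 to −20 °C
Reagents that add atoms: none
Why: the tetrasubstituted enolate of the cis-fused bicyclic lactone should be alkylated by the reactive α-bromo ester on the convex face, anti to the C9–C11 bond, which sets the quaternary centre C10 (enolate alkylation).

**Step 8**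
Reactants: 12 dialkylated lactone
Product: 14 enone in which the C10 arm is C1H2–C2(=O)–C3H=C4Me2, via tertiary propargylic alcohol 13 (not isolated)
Conditions: Bu4NReO4 (cat.), p-TsOH·H2O (cat.), H2O (1 equiv), CH2Cl2, rt
Reagents that add atoms: none
Why: acid removes the silyl ether and the perrhenate-catalysed Meyer–Schuster rearrangement shifts the tertiary propargylic hydroxyl to C2, which should give the β,β-dimethyl enone without touching the lactone, the ester or the dithiane.

**Step 9**
Reactants: 14 enone
Product: 16 spiro bis-lactone (δ-lactone C10–C5H2–C6(=O)–O–C2H(CH=CMe2)–C1H2 spiro at C10 to the γ-lactone; 2S; alkenyl group cis to C20), via hydroxy ester 15 (not isolated)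
Conditions: (R)-2-methyl-CBS-oxazaborolidine (cat.), catecholborane, toluene, −78 °C; then pyridinium p-toluenesulfonate (cat.), toluene, 50 °C
Reagents that add atoms: none
Why: the CBS reduction should deliver hydride to the enone carbonyl with the alkenyl group as the larger substituent and so set (S)-C2, and the carbinol then lactonises onto the unhindered methyl ester (helped by the quaternary C10) in preference to the α-quaternary γ-lactone carbonyl.

**Step 10**
Reactants: 16 spiro bis-lactone
Product: 19 ring A acid (C6OOH on C5; C5 S; C2=C3 alkene; C4 gem-dimethyl; spiro at C10 to the γ-lactone), via silyl ketene acetal 17 (not isolated), via trimethylsilyl ester 18 (not isolated)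
Conditions: LiN(iPr)2, Me3SiCl/Et3N, THF, −78 °C; then toluene, 100 °C; then 1 M HCl, THF, rt
Reagents that add atoms: none
Why: LiN(iPr)2 removes a C5 proton of the δ-lactone (the only enolisable site, since C10 of the γ-lactone is quaternary and the dithiane C–H is too weakly acidic) and Me3SiCl traps the cyclic silyl ketene acetal 17, which on heating should undergo a concerted [3,3] shift through a boat, bicyclo[2.2.2]-like transition state in which C5 bonds to C4 while the C2–O bond breaks. The closest known reaction type is the Ireland–Claisen rearrangement of 6-alkenyl δ-lactone silyl ketene acetals to cyclohex-3-enecarboxylic acids (lactone-to-carbocycle ring contraction). Ring A (C10–C1–C2=C3–C4–C5) closes suprafacially at the expense of the six-membered lactone, so the closure is pericyclic and the ring-bound ketene acetal geometry is fixed. The new stereocentre C5 is set by the (S)-carbinol C2: the CMe2 terminus can reach C5 only on the lactone face that carries the alkenyl group (cis to C20, trans to C9), which places C6 cis to C9 as in the target, while C4 becomes quaternary but is not stereogenic. The step needs site-selective enolisation and rearrangement faster than elimination of the allylic carboxylate; the first is secured by the absence of other α-hydrogens, the second by the inside methyl group facing the flat C20 carbonyl and not ring C.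

**Step 11**
Reactants: 19 ring A acid
Product: 20 triol (C6H2OH on C5, C20H2OH on C10, tertiary C8–OH; dithiane on C8)
Conditions: LiAlH4, THF, 0 °C to reflux; aq. NaOH work-up
Reagents that add atoms: none
Why: LiAlH4 reduces the hindered carboxylic acid and the γ-lactone in one operation, and with no other carbonyl group present no selectivity is required (hydride reduction).

**Step 12**
Reactants: 20 triol
Product: 22 δ-lactol C10–C20H2–O–C7H(OH)–C8(OH) (mixture of anomers; free C6H2OH), via hydroxy aldehyde 21 (not isolated)
Conditions: MeI, CaCO3, MeCN/H2O, 45 °C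
Reagents that add atoms: water, O
Why: alkylative hydrolysis of the dithiane frees the C7 aldehyde, which should close with the C20 hydroxyl to the six-membered lactol in preference to the seven-membered one with C6–OH; no stereocentre of the target is touched.

**Step 13**
Reactants: 22 lactol
Product: 23 allylic diol (new C1–OH in ring A and new C15H2OH on the side chain; epimers at C1)
Conditions: SeO2, tBuOOH, CH2Cl2, rt
Reagents that add atoms: selenium dioxide, O=[Se]=O; tert-butyl hydroperoxide, CC(C)(C)OO
Why: the SeO2 allylic hydroxylation (ene reaction then [2,3] shift, Riley oxidation) should take the methyl group of the isopropenyl unit and, in ring A, C1, which is the only allylic C–H of the C2=C3 alkene because C4 is quaternary; the C1 centre is removed in step 14.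

**Step 14**
Reactants: 23 allylic diol
Product: 25 bridged keto lactol (the target at the lactol oxidation level), via enone enal 24 (not isolated)
Conditions: MnO2, CH2Cl2, rt; then pyridinium p-toluenesulfonate (cat.), CH2Cl2, rt
Reagents that add atoms: none
Why: MnO2 oxidises only the two allylic alcohols to the C1 enone and the C15 enal, and the C6 hydroxyl then adds to C3 in a 5-exo oxa-Michael reaction that is possible only cis to C6, which sets C3.

**Step 15**
Reactants: 25 bridged keto lactol
Product: 26 CNP0525385.1 (target)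
Conditions: Pr4NRuO4 (cat.), N-methylmorpholine N-oxide, 4 Å molecular sieves, CH2Cl2, rt
Reagents that add atoms: none
Why: the Ley–Griffith oxidation converts the lactol into the δ-lactone under anhydrous conditions that should spare the aldehyde, the tertiary alcohol and the β-alkoxy ketone.

**Compound list**

1 | cyclohex-2-en-1-one | O=C1C=CCCC1 | starting material
2 | methyl bromoacetate | COC(=O)CBr | starting material
3 | methyl 2-(2-oxocyclohex-3-en-1-yl)acetate (racemic) | COC(=O)CC1CCC=CC1=O | intermediate
4 | 4,4,5,5-tetramethyl-2-(prop-1-en-2-yl)-1,3,2-dioxaborolane | C=C(C)B1OC(C)(C)C(C)(C)O1 | starting material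
5 | methyl 2-[(1S,4R)-2-oxo-4-(prop-1-en-2-yl)cyclohexyl]acetate | C=C(C)[C@@H]1CC[C@@H](CC(=O)OC)C(=O)C1 | intermediate
6 | 1,3-dithiane | C1CSCSC1 | starting material
7 | (3aS,6R,7aS)-7a-(1,3-dithian-2-yl)-6-(prop-1-en-2-yl)hexahydro-1-benzofuran-2(3H)-one | C=C(C)[C@@H]1CC[C@H]2CC(=O)O[C@@]2(C3SCCCS3)C1 | intermediate
8 | trimethyl[(2-methylbut-3-yn-2-yl)oxy]silane | C#CC(C)(C)O[Si](C)(C)C | starting material
9 | 4-methyl-4-[(trimethylsilyl)oxy]pent-2-yn-1-ol | OCC#CC(C)(C)O[Si](C)(C)C | intermediate
10 | [(5-bromo-2-methylpent-3-yn-2-yl)oxy]trimethylsilane | BrCC#CC(C)(C)O[Si](C)(C)C | intermediate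
11 | lactone 7 with the silyloxypentynyl arm on C10, cis to H-9 | C=C(C)[C@@H]1CC[C@H]2[C@H](CC#CC(C)(C)O[Si](C)(C)C)C(=O)O[C@@]2(C3SCCCS3)C1 | intermediate
12 | lactone with quaternary C10: CH2CO2Me arm on the face of H-9, silyloxypentynyl arm on the face of C11 | C=C(C)[C@@H]1CC[C@H]2[C@@](CC(=O)OC)(CC#CC(C)(C)O[Si](C)(C)C)C(=O)O[C@@]2(C3SCCCS3)C1 | intermediate
13 | tertiary propargylic alcohol from 12 | C=C(C)[C@@H]1CC[C@H]2[C@@](CC(=O)OC)(CC#CC(C)(C)O)C(=O)O[C@@]2(C3SCCCS3)C1 | intermediate
14 | enone with the arm C1H2–C2(=O)–C3H=C4Me2 | C=C(C)[C@@H]1CC[C@H]2[C@@](CC(=O)OC)(CC(=O)C=C(C)C)C(=O)O[C@@]2(C3SCCCS3)C1 | intermediate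
15 | (2S)-allylic alcohol hydroxy ester | C=C(C)[C@@H]1CC[C@H]2[C@@](CC(=O)OC)(C[C@H](O)C=C(C)C)C(=O)O[C@@]2(C3SCCCS3)C1 | intermediate
16 | spiro bis-lactone (2S; alkenyl cis to C20) | C=C(C)[C@@H]1CC[C@H]2[C@]3(CC(=O)O[C@H](C=C(C)C)C3)C(=O)O[C@@]2(C4SCCCS4)C1 | intermediate
17 | cyclic trimethylsilyl ketene acetal of 16 | C=C(C)[C@@H]1CC[C@H]2[C@]3(C=C(O[Si](C)(C)C)O[C@H](C=C(C)C)C3)C(=O)O[C@@]2(C4SCCCS4)C1 | intermediate
18 | trimethylsilyl ester of 19 | C=C(C)[C@@H]1CC[C@H]2[C@@]3(CC=CC(C)(C)[C@@H]3C(=O)O[Si](C)(C)C)C(=O)O[C@@]2(C4SCCCS4)C1 | intermediate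
19 | ring A acid (5S; C6OOH cis to C9) | C=C(C)[C@@H]1CC[C@H]2[C@@]3(CC=CC(C)(C)[C@@H]3C(=O)O)C(=O)O[C@@]2(C4SCCCS4)C1 | intermediate
20 | triol with dithiane | C=C(C)[C@@H]1CC[C@@H]([C@]2(CO)CC=CC(C)(C)[C@@H]2CO)[C@](O)(C3SCCCS3)C1 | intermediate
21 | α-hydroxy aldehyde triol | C=C(C)[C@@H]1CC[C@@H]([C@]2(CO)CC=CC(C)(C)[C@@H]2CO)[C@](O)(C=O)C1 | intermediate
22 | δ-lactol (anomers) | C=C(C)[C@@H]1CC[C@H]2[C@]3(COC(O)[C@]2(O)C1)CC=CC(C)(C)[C@@H]3CO | intermediate
23 | allylic diol (C1–OH, C15–OH; C1 epimers) | C=C(CO)[C@@H]1CC[C@H]2[C@]3(COC(O)[C@]2(O)C1)C(O)C=CC(C)(C)[C@@H]3CO | intermediate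
24 | enone enal | C=C(C=O)[C@@H]1CC[C@H]2[C@]3(COC(O)[C@]2(O)C1)C(=O)C=CC(C)(C)[C@@H]3CO | intermediate
25 | bridged keto lactol | C=C(C=O)[C@@H]1CC[C@H]2[C@]3(COC(O)[C@]2(O)C1)C(=O)C[C@@H]1OC[C@H]3C1(C)C | intermediate
26 | CNP0525385.1 | C=C(C=O)[C@@H]1CC[C@H]2[C@]3(COC(=O)[C@]2(O)C1)C(=O)C[C@@H]1OC[C@H]3C1(C)C | target

Total step count: 15. Longest linear sequence: 13 (steps 1–3 and 6–15; steps 4–5 make bromide 10).

**Steps most likely to fail**

Step 13. The isopropenyl group should react much faster than the hindered C2=C3 alkene, so forcing the second hydroxylation may over-oxidise the side chain while C1 stays incomplete (poor matching of the two site rates). The fallback sets out from 22 and comes back at 25. Lactol 22 is acetylated (Ac2O, pyridine, DMAP) to the diacetate F1. Allylic oxidation with CrO3·3,5-dimethylpyrazole gives the enone diacetate F2. K2CO3 in MeOH removes both acetates, and the freed C6 hydroxyl adds to the enone to give the bridged keto lactol with intact isopropenyl group F3. SeO2/tBuOOH then has only the isopropenyl group to hydroxylate and gives the allylic alcohol F4, and MnO2 oxidation of F4 gives 25.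

Step 10. The boat transition state must join a neopentyl-type ketene acetal carbon to a fully substituted alkene terminus; if it is too slow, the silyl ketene acetal may be lost by C-silylation or by elimination of the allylic carboxylate to a diene. The fallback sets out from 14 and comes back at 20. CBS reduction of 14 without the acid treatment gives hydroxy ester 15, which is converted with ClP(O)(OEt)2 and pyridine into the allylic diethyl phosphate F5. KN(SiMe3)2 forms the ester enolate, which closes ring A by an intramolecular syn-SN2′ alkylation at C4 to give the ring A methyl ester F6. LiAlH4 reduces the ester and the γ-lactone of F6 to triol 20.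

Step 7. The dithianyl group on C8 lies on the face from which the electrophile must come, so facial selectivity at the tetrasubstituted enolate may be poor or reversed. The fallback for the reversed case sets out from 7 and comes back at 12, exchanging the order of the two arms. Lactone 7 is alkylated first with tert-butyl bromoacetate (LiN(iPr)2) to the tert-butyl ester lactone F7. Me3SiOTf/2,6-lutidine cleaves the tert-butyl ester to the acid F8. LiN(iPr)2 (2 equiv) gives the carboxylate–lactone enolate dianion, in which the carboxylate arm is not enolised, and alkylation with 10 on the same face gives the dialkylated acid F9. Me3SiCHN2 then gives 12.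

**Further compounds**

F1 | step 13 | diacetate of lactol 22 (anomeric and C6 acetates) | C=C(C)[C@@H]1CC[C@H]2[C@]3(COC(OC(C)=O)[C@]2(O)C1)CC=CC(C)(C)[C@@H]3COC(C)=O
F2 | step 13 | enone diacetate | C=C(C)[C@@H]1CC[C@H]2[C@]3(COC(OC(C)=O)[C@]2(O)C1)C(=O)C=CC(C)(C)[C@@H]3COC(C)=O
F3 | step 13 | bridged keto lactol with isopropenyl group | C=C(C)[C@@H]1CC[C@H]2[C@]3(COC(O)[C@]2(O)C1)C(=O)C[C@@H]1OC[C@H]3C1(C)C
F4 | step 13 | bridged keto lactol with 3-hydroxyprop-1-en-2-yl group | C=C(CO)[C@@H]1CC[C@H]2[C@]3(COC(O)[C@]2(O)C1)C(=O)C[C@@H]1OC[C@H]3C1(C)C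
F5 | step 10 | allylic diethyl phosphate of 15 | C=C(C)[C@@H]1CC[C@H]2[C@@](CC(=O)OC)(C[C@H](OP(=O)(OCC)OCC)C=C(C)C)C(=O)O[C@@]2(C3SCCCS3)C1
F6 | step 10 | methyl ester of ring A acid 19 | C=C(C)[C@@H]1CC[C@H]2[C@@]3(CC=CC(C)(C)[C@@H]3C(=O)OC)C(=O)O[C@@]2(C4SCCCS4)C1
F7 | step 7 | lactone 7 with CH2CO2tBu arm on C10 | C=C(C)[C@@H]1CC[C@H]2[C@@H](CC(=O)OC(C)(C)C)C(=O)O[C@@]2(C3SCCCS3)C1
F8 | step 7 | lactone 7 with CH2CO2H arm on C10 | C=C(C)[C@@H]1CC[C@H]2[C@@H](CC(=O)O)C(=O)O[C@@]2(C3SCCCS3)C1
F9 | step 7 | dialkylated lactone acid (free acid of 12) | C=C(C)[C@@H]1CC[C@H]2[C@@](CC(=O)O)(CC#CC(C)(C)O[Si](C)(C)C)C(=O)O[C@@]2(C3SCCCS3)C1
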